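The isoflavan is cut across ring C at C3–C4 and O1–C2. Ring A can serve as an ortho-quinone methide because C4a carries the C4 methylene next to C8a, which bears O1, while C2 and C3 belong to a ring-B arylacetaldehyde. In a single operation a chiral secondary amine turns that aldehyde into an enamine, which alkylates the methide carbon, fixes the only stereocentre (C3) and lets the C8a phenol close ring C as a lactol. The precursors are 2,6-dihydroxy-4-methoxy-3-(tosylmethyl)benzaldehyde, both phenols free, and the bis-silylated (2,4-dihydroxy-3-prenylphenyl)acetaldehyde. Borohydride opening, Mitsunobu re-closure and desilylation finish the synthesis.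

Key step: step 7

Remarks before the steps (prenyl = 3-methylbut-2-en-1-yl; TBS = tert-butyldimethylsilyl; isoflavan numbering O1, C2, C3, C4, C4a, C5–C8, C8a, ring B primed):
- Assumption: the target is 3R (priorities C2 > C1' > C4 > H), and the same descriptor holds for 13, 14, 15 and 16.
- Structure check: in sulfone 5 the sulfonylmethyl carbon lies between the methoxy-bearing carbon and a hydroxyl-bearing carbon that is itself next to the formyl carbon. This reproduces C5 / C4a(C4) / C8a(O1) / C8(CHO) of the target, and aldehyde 11 reproduces C2, C3 and ring B. No skeletal correction is needed.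
- Precursor design, ring A: both phenols stay free. Aldehyde 2 is then symmetric, so sulfonylmethylation has one possible site. The ortho- and para-quinoid methides converge on one adduct, and only the C8a hydroxyl can reach C2.
- Precursor design, ring B: both phenols are silylated, so the 2'-OH cannot lactolise onto its own side-chain aldehyde or add to the prenyl group. The silyl ethers are removed by fluoride without acid.
- Catalyst antipode: the R-configured diphenylprolinol silyl ether is assigned to 3R by the usual shielding model of the anti E-enamine. The alpha-aryl group outranks the new CH2Ar branch, so the descriptor is opposite to that of alpha-alkyl aldehydes made with the same catalyst.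
- End game: lactol 14 is opened by hydride and re-closed, not deoxygenated with silane and Lewis acid. Ionic hydrogenation would also attack the electron-rich C8 formyl group, and O1, deactivated by that group, ionises reluctantly. Lactol 14 is a ring–chain tautomeric system, and the borohydride of step 8 acts on its open hydroxy-aldehyde form.

**Step 1**
Reactants: 1 2,4,6-trihydroxybenzaldehyde
Product: 2 2,6-dihydroxy-4-methoxybenzaldehyde
Conditions: MeI (1.05 equiv), NaHCO3 (1.1 equiv), DMF, rt
Reagents that add atoms: methyl iodide, CI
Why: The 4-OH, para to the formyl group, is the most acidic hydroxyl and is not held in the hydrogen bond to the carbonyl as the two ortho hydroxyls are, so one equivalent of MeI under weak base should give the 4-methyl ether by Williamson alkylation.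

**Step 2**
Reactants: 2 2,6-dihydroxy-4-methoxybenzaldehyde; 3 sodium p-toluenesulfinate
Product: 5 2,6-dihydroxy-4-methoxy-3-[(4-methylphenyl)sulfonylmethyl]benzaldehyde, via hydroxymethyl phenol 4 (not isolated)
Conditions: 37% aq CH2O (1.0 equiv, slow addition), 3 (3 equiv), HCO2H/H2O 1:1, rt
Reagents that add atoms: formaldehyde, C=O
Why: Lederer–Manasse hydroxymethylation at one of the two equivalent free ring positions gives benzylic alcohol 4, whose acid-derived benzylic cation is trapped at sulfur by the excess sulfinate (three-component sulfonylmethylation of an electron-rich phenol), the excess outcompeting attack by a second arene.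

**Step 3**
Reactants: 6 2,4-dihydroxybenzaldehyde; 7 prenyl bromide (1-bromo-3-methylbut-2-ene)
Product: 8 2,4-dihydroxy-3-prenylbenzaldehyde
Conditions: 7 (1.0 equiv), KOH (1.1 equiv), H2O, 0 °C to rt
Reagents that add atoms: none
Why: In water the phenoxide oxygen is solvated and the ambident anion alkylates at carbon, preferentially at C3 between the two oxygens, so direct C-prenylation of the resorcinol unit should give 8, separable from O-prenyl and C5-prenyl isomers.

**Step 4**
Reactants: 8 2,4-dihydroxy-3-prenylbenzaldehyde
Product: 9 2,4-bis(tert-butyldimethylsilyloxy)-3-prenylbenzaldehyde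
Conditions: TBSOTf (2.5 equiv), 2,6-lutidine (4 equiv), CH2Cl2, 0 °C
Reagents that add atoms: tert-butyldimethylsilyl trifluoromethanesulfonate, CC(C)(C)[Si](C)(C)OS(=O)(=O)C(F)(F)F
Why: A silyl triflate with a hindered pyridine base silylates both phenols, including the hydrogen-bonded 2-OH flanked by the prenyl and formyl groups, without affecting the alkene or the aldehyde (standard O-silylation).

**Step 5**
Reactants: 9 2,4-bis(tert-butyldimethylsilyloxy)-3-prenylbenzaldehyde
Product: 10 1-(2-methoxyethenyl)-2,4-bis(tert-butyldimethylsilyloxy)-3-prenylbenzene (E/Z mixture)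
Conditions: Ph3P(CH2OMe)Cl (1.5 equiv), NaN(SiMe3)2 (1.45 equiv), THF, 0 °C to rt
Reagents that add atoms: (methoxymethyl)triphenylphosphonium chloride, COC[P+](c1ccccc1)(c1ccccc1)c1ccccc1.[Cl-]
Why: Wittig methoxymethylenation with the non-stabilised ylide converts the non-enolisable aryl aldehyde into the one-carbon-homologous enol ether, whose double-bond geometry is of no consequence, under conditions that leave aryl silyl ethers and the prenyl alkene intact.

**Step 6**
Reactants: 10 1-(2-methoxyethenyl)-2,4-bis(tert-butyldimethylsilyloxy)-3-prenylbenzene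
Product: 11 2-[2,4-bis(tert-butyldimethylsilyloxy)-3-prenylphenyl]acetaldehyde
Conditions: 2 M aq HCl, THF, rt; used at once
Reagents that add atoms: water, O
Why: Acid-catalysed enol-ether hydrolysis (C-protonation, hydration of the oxocarbenium ion, loss of methanol) should release the arylacetaldehyde under conditions much milder than those needed to protonate the trisubstituted prenyl alkene or to cleave phenolic silyl ethers.

**Step 7**
Reactants: 5 2,6-dihydroxy-4-methoxy-3-[(4-methylphenyl)sulfonylmethyl]benzaldehyde; 11 2-[2,4-bis(tert-butyldimethylsilyloxy)-3-prenylphenyl]acetaldehyde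
Product: 14 (3R)-3-[2,4-bis(tert-butyldimethylsilyloxy)-3-prenylphenyl]-2,7-dihydroxy-5-methoxychromane-8-carbaldehyde (lactol; both C2 epimers), via ortho-quinone methide 12 (not isolated), via open-chain aldehyde 13 (not isolated)
Conditions: 11 (1.5 equiv), (R)-2-[diphenyl(trimethylsilyloxy)methyl]pyrrolidine (20 mol %), NaHCO3 (2 equiv), CH2Cl2/H2O, 0 °C
Reagents that add atoms: water, O (supplies the C2 hydroxyl oxygen on hydrolysis of the iminium ion; the carbonyl oxygen of 11 leaves as water on enamine formation)
Why: Bicarbonate deprotonates the acidic phenol of 5 and E1cB loss of p-toluenesulfinate releases methide 12 (its para-quinoid tautomer leads to the same adduct); the E-enamine of 11 then adds through its alpha carbon to the unsubstituted methide carbon (C3–C4), ring A rearomatises, and hydrolysis of the iminium ion frees aldehyde 13 and the catalyst. The closest known reaction is the aminocatalytic formal [4+2] annulation (Michael addition then hemiacetalisation) of enolisable aldehydes with ortho-quinone methides generated in situ from 2-(sulfonylmethyl)phenols, which gives chroman-2-ols. Ring C closes by 6-exo-trig attack of the C8a hydroxyl on the C2 carbonyl (O1–C2). C3 is set by the catalyst, whose diphenyl(silyloxy)methyl group blocks one face of the anti E-enamine so that the methide is taken up on the open face, expected to give 3R with the R catalyst, while the anomeric C2 is uncontrolled and is removed in step 8. The step needs C-alkylation by the enamine to outrun capture of 12 by the electron-rich C6–H of a second ring-A molecule and condensation of the amine with the ring-A formyl group. The doubly hydrogen-bonded, vinylogous-acid character of that formyl group, the excess of 11 and the slow two-phase release of 12 should secure this, and fast lactol closure limits re-enolisation at C3.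

**Step 8**
Reactants: 14 (3R)-lactol
Product: 15 3-[(2R)-2-[2,4-bis(tert-butyldimethylsilyloxy)-3-prenylphenyl]-3-hydroxypropyl]-2,6-dihydroxy-4-methoxybenzaldehyde
Conditions: NaBH4 (1.5 equiv), THF/EtOH, −20 °C; then aq NH4Cl
Reagents that add atoms: none
Why: The lactol is in ring–chain equilibrium with its open hydroxy-aldehyde tautomer, which in the basic borohydride medium is held as the phenoxide and whose aliphatic carbonyl is reduced much faster than the ring-A formyl group (a chelated vinylogous carboxylate as its phenoxide) and faster than C3 can enolise, so chemoselective borohydride reduction of the lactol through its open form should give the configurationally stable diol.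

**Step 9**
Reactants: 15 (R)-diol
Product: 16 (3R)-3-[2,4-bis(tert-butyldimethylsilyloxy)-3-prenylphenyl]-7-hydroxy-5-methoxychromane-8-carbaldehyde
Conditions: PPh3 (1.5 equiv), DIAD (1.5 equiv), THF (0.01 M), 0 °C to rt
Reagents that add atoms: none
Why: Intramolecular Mitsunobu etherification, in which the acidic C8a phenol displaces the primary oxyphosphonium group in a 6-exo-tet closure that does not involve C3, while the second free phenol cannot reach the chain and high dilution suppresses intermolecular alkylation.

**Step 10**
Reactants: 16 (3R)-bis-silyl isoflavan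
Product: 17 (3R)-3-(2,4-dihydroxy-3-prenylphenyl)-7-hydroxy-5-methoxychromane-8-carbaldehyde (target, CNP0399843.1)
Conditions: Bu4NF (2.5 equiv), AcOH (2.5 equiv), THF, 0 °C
Reagents that add atoms: none
Why: Buffered fluoride cleaves both aryl silyl ethers through Si–F bond formation under non-acidic conditions, which leaves the aldehyde, the prenyl group and C3 untouched and avoids acid-induced cyclisation of the 2'-OH onto the prenyl group.

**Compound list**
1 | 2,4,6-trihydroxybenzaldehyde | O=Cc1c(O)cc(O)cc1O | starting material
2 | 2,6-dihydroxy-4-methoxybenzaldehyde | COc1cc(O)c(C=O)c(O)c1 | intermediate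
3 | sodium p-toluenesulfinate | Cc1ccc(S(=O)[O-])cc1.[Na+] | starting material
4 | 2,6-dihydroxy-3-(hydroxymethyl)-4-methoxybenzaldehyde | COc1cc(O)c(C=O)c(O)c1CO | intermediate (not isolated)
5 | 2,6-dihydroxy-4-methoxy-3-[(4-methylphenyl)sulfonylmethyl]benzaldehyde | COc1cc(O)c(C=O)c(O)c1CS(=O)(=O)c1ccc(C)cc1 | intermediate
6 | 2,4-dihydroxybenzaldehyde | O=Cc1ccc(O)cc1O | starting material
7 | prenyl bromide | CC(C)=CCBr | starting material
8 | 2,4-dihydroxy-3-prenylbenzaldehyde | O=Cc1ccc(O)c(CC=C(C)C)c1O | intermediate
9 | 2,4-bis(tert-butyldimethylsilyloxy)-3-prenylbenzaldehyde | O=Cc1ccc(O[Si](C)(C)C(C)(C)C)c(CC=C(C)C)c1O[Si](C)(C)C(C)(C)C | intermediate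
10 | 1-(2-methoxyethenyl)-2,4-bis(tert-butyldimethylsilyloxy)-3-prenylbenzene (E/Z mixture) | COC=Cc1ccc(O[Si](C)(C)C(C)(C)C)c(CC=C(C)C)c1O[Si](C)(C)C(C)(C)C | intermediate
11 | 2-[2,4-bis(tert-butyldimethylsilyloxy)-3-prenylphenyl]acetaldehyde | O=CCc1ccc(O[Si](C)(C)C(C)(C)C)c(CC=C(C)C)c1O[Si](C)(C)C(C)(C)C | intermediate
12 | 2-hydroxy-4-methoxy-5-methylidene-6-oxocyclohexa-1,3-diene-1-carbaldehyde (ortho-quinone methide) | C=C1C(=O)C(C=O)=C(O)C=C1OC | intermediate (not isolated)
13 | (2R)-2-[2,4-bis(tert-butyldimethylsilyloxy)-3-prenylphenyl]-3-(3-formyl-2,4-dihydroxy-6-methoxyphenyl)propanal | COc1cc(O)c(C=O)c(O)c1C[C@H](c1ccc(O[Si](C)(C)C(C)(C)C)c(CC=C(C)C)c1O[Si](C)(C)C(C)(C)C)C=O | intermediate (not isolated)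
14 | (3R)-3-[2,4-bis(tert-butyldimethylsilyloxy)-3-prenylphenyl]-2,7-dihydroxy-5-methoxychromane-8-carbaldehyde (C2 epimers) | COc1cc(O)c(C=O)c2c1C[C@H](c1ccc(O[Si](C)(C)C(C)(C)C)c(CC=C(C)C)c1O[Si](C)(C)C(C)(C)C)C(O)O2 | intermediate
15 | 3-[(2R)-2-[2,4-bis(tert-butyldimethylsilyloxy)-3-prenylphenyl]-3-hydroxypropyl]-2,6-dihydroxy-4-methoxybenzaldehyde | COc1cc(O)c(C=O)c(O)c1C[C@H](c1ccc(O[Si](C)(C)C(C)(C)C)c(CC=C(C)C)c1O[Si](C)(C)C(C)(C)C)CO | intermediate
16 | (3R)-3-[2,4-bis(tert-butyldimethylsilyloxy)-3-prenylphenyl]-7-hydroxy-5-methoxychromane-8-carbaldehyde | COc1cc(O)c(C=O)c2c1C[C@H](c1ccc(O[Si](C)(C)C(C)(C)C)c(CC=C(C)C)c1O[Si](C)(C)C(C)(C)C)CO2 | intermediate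
17 | (3R)-3-(2,4-dihydroxy-3-prenylphenyl)-7-hydroxy-5-methoxychromane-8-carbaldehyde | COc1cc(O)c(C=O)c2c1C[C@H](c1ccc(O)c(CC=C(C)C)c1O)CO2 | target

**Step count**
Total: 10 steps. Longest linear sequence: 8 steps (steps 3 to 10, from 2,4-dihydroxybenzaldehyde).

**Steps most likely to fail**

1. Step 7. The enamine addition may show poor facial selectivity, the methide may be consumed by C-alkylation of a second ring-A molecule, or the C3 centre may erode through ring–chain tautomerism of the lactol in the basic medium. The fallback gives up catalytic enantiocontrol and sets out from 5 and 11. The two are joined with pyrrolidine (20 mol %) and NaHCO3 in CH2Cl2/H2O, which should give the racemic lactol F1. Reduction with NaBH4 under the conditions of step 8 should give the racemic diol F2, which cannot epimerise. F2 is resolved by preparative supercritical-fluid chromatography on a polysaccharide chiral stationary phase. The R enantiomer is compound 15, where the route is rejoined before step 9, and the (S)-diol F3 is set aside.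

2. Step 3. O-alkylation, alkylation at C5 and double prenylation may dominate over C3-alkylation. The fallback replaces direct alkylation by a sigmatropic delivery and sets out from 6. Alkylation of the non-chelated 4-OH with 3-chloro-3-methylbut-1-yne (K2CO3, KI and CuI catalytic, acetone, reflux) should give 2-hydroxy-4-[(2-methylbut-3-yn-2-yl)oxy]benzaldehyde F4. Semihydrogenation (H2, Pd on CaCO3 poisoned with Pb(OAc)2, quinoline, EtOAc) should give 2-hydroxy-4-[(2-methylbut-3-en-2-yl)oxy]benzaldehyde F5. Heating F5 in N,N-diethylaniline (about 130 °C) should bring about an aromatic Claisen rearrangement that places the prenyl group on C3, the position favoured by bond fixation in the chelated salicylaldehyde, and returns the route to 8.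

3. Step 2. The benzylic cation may be captured by a second arene to give a methylene-bridged dimer, or substitution may occur twice (C3 and C5). The fallback installs the benzylic carbon as a Mannich base and sets out from 2. Aminomethylation with dimethylmethylideneammonium iodide (CH2Cl2, rt; aq NaHCO3 work-up) should give 3-[(dimethylamino)methyl]-2,6-dihydroxy-4-methoxybenzaldehyde F6. The iminium ion is supplied stoichiometrically and the protonated product does not ionise at room temperature, so no benzylic cation meets a second arene. Heating F6 with 3 in AcOH/DMF (90 °C) should exchange the amine for the sulfinate by elimination–addition and return the route to 5.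

**Further compounds**
F1 | step 7 | racemic 3-[2,4-bis(tert-butyldimethylsilyloxy)-3-prenylphenyl]-2,7-dihydroxy-5-methoxychromane-8-carbaldehyde | COc1cc(O)c(C=O)c2c1CC(c1ccc(O[Si](C)(C)C(C)(C)C)c(CC=C(C)C)c1O[Si](C)(C)C(C)(C)C)C(O)O2
F2 | step 7 | racemic 3-[2-[2,4-bis(tert-butyldimethylsilyloxy)-3-prenylphenyl]-3-hydroxypropyl]-2,6-dihydroxy-4-methoxybenzaldehyde | COc1cc(O)c(C=O)c(O)c1CC(c1ccc(O[Si](C)(C)C(C)(C)C)c(CC=C(C)C)c1O[Si](C)(C)C(C)(C)C)CO
F3 | step 7 | 3-[(2S)-2-[2,4-bis(tert-butyldimethylsilyloxy)-3-prenylphenyl]-3-hydroxypropyl]-2,6-dihydroxy-4-methoxybenzaldehyde | COc1cc(O)c(C=O)c(O)c1C[C@@H](c1ccc(O[Si](C)(C)C(C)(C)C)c(CC=C(C)C)c1O[Si](C)(C)C(C)(C)C)CO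
F4 | step 3 | 2-hydroxy-4-[(2-methylbut-3-yn-2-yl)oxy]benzaldehyde | O=Cc1ccc(OC(C)(C)C#C)cc1O
F5 | step 3 | 2-hydroxy-4-[(2-methylbut-3-en-2-yl)oxy]benzaldehyde | O=Cc1ccc(OC(C)(C)C=C)cc1O
F6 | step 2 | 3-[(dimethylamino)methyl]-2,6-dihydroxy-4-methoxybenzaldehyde | COc1cc(O)c(C=O)c(O)c1CN(C)C
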